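**Plan**

1. Retrosynthesis: the oleate C15–O acyl bond is cut last and a temporary oxygen is put back on C1. One retro-event then cuts C8–C9 and returns the C5–C10 bond to C1–C5, which opens ring B and shrinks ring A (C1–C5, C10) to a cyclopentane (C1–C5). The cyclopentane is cut at C5–C6, C4–C18 and C1–C10.
2. Enabling feature: C9 carries the side chain next to the exocyclic C8=C17 methylene, which is what a terminal alkyne leaves behind when a C9=C10 alkene attacks its inner carbon. Quaternary C10 sits next to C1, a CH2 that can have been a silyloxy carbon. A 1-alkenyl-2-butynylcyclopentyl silyl ether can therefore give rings A and B in one cationic event.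
3. Forward: geraniol gives the E-alkenyl unit (C9–C16, C20), which is added to a 3-oxocyclopentenecarboxylate (C1–C5, C19). Conjugate addition of the butynyl unit (C6–C8, C17) and C4 methylation follow. Enyne cyclisation/1,2-shift catalysed by [(t-Bu)2(2-biphenylyl)P]Au(NCMe)SbF6 closes ring B (seven-membered, contracted to six) and enlarges ring A (five to six). C1 deoxygenation, fluoride deprotection and oleoylation finish the route.
4. Stereochemistry: one catalyst-controlled carbinol centre (C1, destroyed later) relays to C5 (CuBr·SMe2-catalysed Grignard addition anti to the silyloxy group) and to C4 (methylation anti to the C5 chain). In the cascade the E-alkene geometry and same-face addition fix C9 and C10, and migration of C5 with retention from the cis-disposed cyclopentane gives the trans ring fusion. Both side-chain alkenes come with fixed geometry from geraniol and oleoyl chloride.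

Key step: step 10

Remark: the target is read as the 15-O-oleate of natural isocupressic acid; labdane numbers (C1–C20, C19 = carboxyl carbon) are used for these atoms in every intermediate, and 3-oxocyclopent-1-ene-1-carboxylic acid is assumed to be a catalogue compound.

**Route**

Step 1
Reactants: 1 geraniol
Product: 2 geranyl tert-butyldiphenylsilyl ether
Conditions: TBDPSCl, imidazole, DMF, rt
Reagents that add atoms: tert-butyl(chloro)diphenylsilane, CC(C)(C)[Si](Cl)(c1ccccc1)c1ccccc1
Why: Silyl ether protection of the primary allylic alcohol should give an ether that tolerates the organometallic, basic and Lewis acidic steps up to step 14.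

Step 2
Reactants: 2 geranyl tert-butyldiphenylsilyl ether
Product: 4 (4E)-6-[(tert-butyldiphenylsilyl)oxy]-4-methylhex-4-enal, via 6,7-epoxygeranyl silyl ether 3 (not isolated)
Conditions: mCPBA, CH2Cl2, 0 °C; then H5IO6, THF/H2O, 0 °C
Reagents that add atoms: 3-chloroperbenzoic acid, O=C(OO)c1cccc(Cl)c1
Why: Prilezhaev epoxidation should select the electron-richer 6,7-alkene over the 2,3-alkene that is deactivated by the allylic oxygen, and periodic acid cleavage of the epoxide should release the isopropylidene carbons as acetone and leave the aldehyde carbon that becomes C9.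

Step 3
Reactants: 4 (4E)-6-[(tert-butyldiphenylsilyl)oxy]-4-methylhex-4-enal
Product: 5 tert-butyl{[(2E)-7,7-dibromo-3-methylhepta-2,6-dien-1-yl]oxy}diphenylsilane
Conditions: CBr4, PPh3, Zn, CH2Cl2, 0 °C → rt
Reagents that add atoms: tetrabromomethane, BrC(Br)(Br)Br
Why: Corey–Fuchs dibromoolefination (a Wittig-type reaction) should add the carbon that becomes C10, the zinc variant avoiding Ph3PBr2 and so sparing the allylic silyl ether.

Step 4
Reactants: 5 tert-butyl{[(2E)-7,7-dibromo-3-methylhepta-2,6-dien-1-yl]oxy}diphenylsilane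
Product: 7 tert-butyl{[(2E)-3-methyloct-2-en-6-yn-1-yl]oxy}diphenylsilane, via lithium acetylide 6 (not isolated)
Conditions: n-BuLi (2.2 equiv), THF, −78 → 0 °C; then MeI, −78 °C → rt
Reagents that add atoms: iodomethane, CI
Why: The second stage of the Corey–Fuchs sequence (Br/Li exchange and Fritsch–Buttenberg–Wiechell shift) should give the acetylide, and its C-methylation installs C20.

Step 5
Reactants: 8 3-oxocyclopent-1-ene-1-carboxylic acid
Product: 9 2-(trimethylsilyl)ethyl 3-oxocyclopent-1-ene-1-carboxylate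
Conditions: Me3SiCH2CH2OH, DCC, DMAP (cat.), CH2Cl2, 0 °C → rt
Reagents that add atoms: 2-(trimethylsilyl)ethanol, C[Si](C)(C)CCO
Why: Steglich esterification should give an ester that fluoride later removes by fragmentation, so that the steric shielding of the C19 carbonyl in the decalin does not matter.

Step 6
Reactants: 7 tert-butyl{[(2E)-3-methyloct-2-en-6-yn-1-yl]oxy}diphenylsilane; 9 2-(trimethylsilyl)ethyl 3-oxocyclopent-1-ene-1-carboxylate
Product: 12 2-(trimethylsilyl)ethyl (3S)-3-{(2E,6E)-8-[(tert-butyldiphenylsilyl)oxy]-6-methylocta-2,6-dien-2-yl}-3-hydroxycyclopent-1-ene-1-carboxylate, via alkenylzirconocene chloride 10 (not isolated), via alkenyl(methyl)zinc 11 (not isolated)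
Conditions: Cp2Zr(H)Cl (excess), CH2Cl2, rt; Me2Zn, toluene, −78 °C; then Ti(O-i-Pr)4 (1.2 equiv), trans-cyclohexane-1,2-diamine bis(2-hydroxycamphor-10-sulfonamide) ligand (10 mol %), 9, toluene, 0 °C → rt
Reagents that add atoms: none
Why: syn-Hydrozirconation of the 2-alkyne should place zirconium on the methyl-bearing carbon (E-alkenyl metal, methyl cis to the chain), and after Zr-to-Zn transmetalation the Ti(O-i-Pr)4/bis(sulfonamide)diol-catalysed enantioselective 1,2-addition of the alkenylzinc to the enone carbonyl should set the (S)-carbinol centre C1 under catalyst control, the ligand enantiomer being chosen accordingly.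

Step 7
Reactants: 12 the (3S)-hydroxy ester
Product: 13 tert-butyldimethylsilyl ether of 12
Conditions: TBSOTf, 2,6-lutidine, CH2Cl2, −78 → 0 °C
Reagents that add atoms: tert-butyldimethylsilyl trifluoromethanesulfonate, CC(C)(C)[Si](C)(C)OS(=O)(=O)C(F)(F)F
Why: Silylation of the tertiary alcohol with the silyl triflate should give the bulky silyloxy group that shields one face of C5 in step 8 and serves as the migration-promoting donor in step 10.

Step 8
Reactants: 13 the silyl ether enoate; 14 (4-bromobut-1-yn-1-yl)trimethylsilane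
Product: 17 2-(trimethylsilyl)ethyl (2S,3S)-3-[(tert-butyldimethylsilyl)oxy]-3-{(2E,6E)-8-[(tert-butyldiphenylsilyl)oxy]-6-methylocta-2,6-dien-2-yl}-2-[4-(trimethylsilyl)but-3-yn-1-yl]cyclopentane-1-carboxylate (epimers at the ester-bearing carbon C4), via butynylmagnesium bromide 15 (not isolated), via silyl ketene acetal 16 (not isolated)
Conditions: 14, Mg, THF, rt; then CuBr·SMe2 (20 mol %), Me3SiCl, 13, THF, −78 → −20 °C; AcOH/H2O work-up
Reagents that add atoms: none
Why: The CuBr·SMe2-catalysed, chlorosilane-accelerated conjugate addition of the Grignard reagent to the enoate should occur at C5 anti to the allylic C–O bond (stereoelectronic preference reinforced by the silyl group lying over that face), which places the butynyl chain cis to the alkenyl group, while C4 forms as an epimer mixture that converges in step 9.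

Step 9
Reactants: 17 the conjugate adduct
Product: 20 2-(trimethylsilyl)ethyl (1S,2S,3S)-2-(but-3-yn-1-yl)-3-[(tert-butyldimethylsilyl)oxy]-3-{(2E,6E)-8-[(tert-butyldiphenylsilyl)oxy]-6-methylocta-2,6-dien-2-yl}-1-methylcyclopentane-1-carboxylate, via lithium ester enolate 18 (not isolated), via C-silylated alkyne 19 (not isolated)
Conditions: LiN(i-Pr)2, THF/DMPU, −78 °C; MeI, −78 → 0 °C; then K2CO3, MeOH, rt
Reagents that add atoms: iodomethane, CI
Why: In this ester enolate alkylation MeI should approach the exocyclic enolate anti to the adjacent C5 chain, so that the ester ends cis to the chain (the future 4β-carboxyl C19) and the new methyl trans (C18), and methanolysis then frees the terminal alkyne.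

Step 10
Reactants: 20 the 1-alkenyl-2-butynylcyclopentyl silyl ether
Product: 21 2-(trimethylsilyl)ethyl 15-[(tert-butyldiphenylsilyl)oxy]-1-oxolabda-8(17),13E-dien-19-oate
Conditions: [(t-Bu)2(2-biphenylyl)P]Au(NCMe)SbF6 (5 mol %), i-PrOH (1.5 equiv), CH2Cl2, 0 °C → rt
Reagents that add atoms: none
Why: Proposed new method: the cationic monovalent gold complex activates the terminal alkyne, C9 of the C9=C10 alkene attacks the inner alkyne carbon C8 (7-exo-dig, Markovnikov, leaving a C17–Au vinyl species and cationic character at tertiary C10), and the C1–C5 bond, parallel to the empty orbital and pushed by the silyloxy lone pair, migrates from C1 to C10 (semipinacol shift), after which the silyl group passes to i-PrOH and protodeauration gives the C8=C17 methylene. The closest known reaction type is the pinacol-terminated cyclisation of 1-alkenyl-2-alkynylcycloalkanol silyl ethers catalysed by cationic phosphine–gold complexes (1,6-enynes, ring-enlarging cyclopentane annulation) and its oxocarbenium parent, the Prins–pinacol reaction; here the tether is one carbon longer. Ring B is closed by C8–C9 bond formation through the seven-membered array C8–C7–C6–C5–C1–C10–C9, which the 1,2-shift contracts to six members by making C5–C10, and the same shift enlarges the cyclopentane C1–C5 to the cyclohexanone ring A (C1–C5, C10). C9 and C10 are set together because C8 and C5 must add to the same face of the E-alkene to form a six-membered ring, which puts C11 cis to the C10 methyl; C5 migrates with retention, and as the alkenyl and butynyl groups are cis on the cyclopentane the least-motion shift leads to the trans ring fusion. The step needs C9 and not C10 as the nucleophilic alkene carbon, C5 and not C2 as the migrating carbon, the alkene and not the silyl ether oxygen as the nucleophile, and the rotamer about C1–C10 that builds ring B on the face away from C4; these should be secured by the tertiary cation at C10, by the tether and higher substitution of C5, by the poor nucleophilicity of the hindered silyl ether, and by the C19 ester on C4, which blocks the other rotamer.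

Step 11
Reactants: 21 the 1-oxolabdadienoate
Product: 22 2-(trimethylsilyl)ethyl 15-[(tert-butyldiphenylsilyl)oxy]-1-hydroxylabda-8(17),13E-dien-19-oate (C1 epimers)
Conditions: NaBH4, MeOH/THF, 0 °C → rt
Reagents that add atoms: none
Why: Hydride reduction of the C1 ketone should leave the hindered quaternary ester untouched and give the secondary alcohol needed for radical deoxygenation, the configuration of the new carbinol centre being immaterial.

Step 12
Reactants: 22 the 1-hydroxy ester
Product: 23 O-(imidazol-1-ylthiocarbonyl) derivative of 22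
Conditions: 1,1'-thiocarbonyldiimidazole, DMAP, ClCH2CH2Cl, 80 °C
Reagents that add atoms: 1,1'-thiocarbonyldiimidazole, S=C(n1ccnc1)n1ccnc1
Why: Thioacylation under neutral conditions (first stage of the Barton–McCombie deoxygenation) should work on the hindered secondary alcohol.

Step 13
Reactants: 23 the thiocarbonylimidazolide
Product: 24 2-(trimethylsilyl)ethyl 15-[(tert-butyldiphenylsilyl)oxy]labda-8(17),13E-dien-19-oate
Conditions: Bu3SnH, AIBN (cat.), toluene, 100 °C
Reagents that add atoms: none
Why: Barton–McCombie radical deoxygenation should remove the temporary C1 oxygen, because the C1 radical has no favourable cyclisation mode (four-ring or 5-endo onto C8=C17, slow 6-exo onto substituted C13) and is reduced by Bu3SnH.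

Step 14
Reactants: 24 the doubly protected isocupressate
Product: 25 isocupressic acid (15-hydroxylabda-8(17),13E-dien-19-oic acid)
Conditions: Bu4NF, THF, rt; aqueous NH4Cl
Reagents that add atoms: none
Why: Fluoride should cleave the silyl ether and, by fragmentation of the 2-silylethyl group with loss of ethene, also the ester, with no nucleophilic attack at the shielded C19 carbonyl.

Step 15
Reactants: 25 isocupressic acid; 26 oleoyl chloride
Product: 27 15-oleoyloxylabda-8(17),13E-dien-19-oic acid (target)
Conditions: 26 (1.1 equiv), pyridine, DMAP (cat.), CH2Cl2, 0 °C; aqueous NaHCO3 work-up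
Reagents that add atoms: none
Why: Esterification with the acyl chloride should be chemoselective for the primary allylic alcohol, since the neopentyl-type C19 acid is not acylated irreversibly and any mixed anhydride should transfer its oleoyl group or hydrolyse on work-up.

**Compound list**

1 | geraniol | CC(C)=CCC/C(C)=C/CO | starting material
2 | geranyl tert-butyldiphenylsilyl ether, tert-butyl{[(2E)-3,7-dimethylocta-2,6-dien-1-yl]oxy}diphenylsilane | CC(C)=CCC/C(C)=C/CO[Si](c1ccccc1)(c1ccccc1)C(C)(C)C | intermediate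
3 | 6,7-epoxygeranyl tert-butyldiphenylsilyl ether (racemic epoxide) | CC1(C)OC1CC/C(C)=C/CO[Si](c1ccccc1)(c1ccccc1)C(C)(C)C | intermediate (not isolated)
4 | (4E)-6-[(tert-butyldiphenylsilyl)oxy]-4-methylhex-4-enal | O=CCC/C(C)=C/CO[Si](c1ccccc1)(c1ccccc1)C(C)(C)C | intermediate
5 | tert-butyl{[(2E)-7,7-dibromo-3-methylhepta-2,6-dien-1-yl]oxy}diphenylsilane | BrC(Br)=CCC/C(C)=C/CO[Si](c1ccccc1)(c1ccccc1)C(C)(C)C | intermediate
6 | lithium (5E)-7-[(tert-butyldiphenylsilyl)oxy]-5-methylhept-5-en-1-yn-1-ide | [Li]C#CCC/C(C)=C/CO[Si](c1ccccc1)(c1ccccc1)C(C)(C)C | intermediate (not isolated)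
7 | tert-butyl{[(2E)-3-methyloct-2-en-6-yn-1-yl]oxy}diphenylsilane | CC#CCC/C(C)=C/CO[Si](c1ccccc1)(c1ccccc1)C(C)(C)C | intermediate
8 | 3-oxocyclopent-1-ene-1-carboxylic acid | O=C1CCC(C(=O)O)=C1 | starting material
9 | 2-(trimethylsilyl)ethyl 3-oxocyclopent-1-ene-1-carboxylate | O=C1CCC(C(=O)OCC[Si](C)(C)C)=C1 | intermediate
10 | chloro{(2E,6E)-8-[(tert-butyldiphenylsilyl)oxy]-6-methylocta-2,6-dien-2-yl}bis(cyclopentadienyl)zirconium | Cl[Zr](C1C=CC=C1)(C1C=CC=C1)/C(C)=C/CC/C(C)=C/CO[Si](c1ccccc1)(c1ccccc1)C(C)(C)C | intermediate (not isolated)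
11 | {(2E,6E)-8-[(tert-butyldiphenylsilyl)oxy]-6-methylocta-2,6-dien-2-yl}(methyl)zinc | C[Zn]/C(C)=C/CC/C(C)=C/CO[Si](c1ccccc1)(c1ccccc1)C(C)(C)C | intermediate (not isolated)
12 | 2-(trimethylsilyl)ethyl (3S)-3-{(2E,6E)-8-[(tert-butyldiphenylsilyl)oxy]-6-methylocta-2,6-dien-2-yl}-3-hydroxycyclopent-1-ene-1-carboxylate | C[Si](C)(C)CCOC(=O)C1=C[C@](O)(/C(C)=C/CC/C(C)=C/CO[Si](c2ccccc2)(c2ccccc2)C(C)(C)C)CC1 | intermediate
13 | 2-(trimethylsilyl)ethyl (3S)-3-[(tert-butyldimethylsilyl)oxy]-3-{(2E,6E)-8-[(tert-butyldiphenylsilyl)oxy]-6-methylocta-2,6-dien-2-yl}cyclopent-1-ene-1-carboxylate | C[Si](C)(C)CCOC(=O)C1=C[C@](O[Si](C)(C)C(C)(C)C)(/C(C)=C/CC/C(C)=C/CO[Si](c2ccccc2)(c2ccccc2)C(C)(C)C)CC1 | intermediate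
14 | (4-bromobut-1-yn-1-yl)trimethylsilane | C[Si](C)(C)C#CCCBr | starting material
15 | [4-(trimethylsilyl)but-3-yn-1-yl]magnesium bromide | C[Si](C)(C)C#CCC[Mg]Br | intermediate (not isolated)
16 | trimethylsilyl 2-(trimethylsilyl)ethyl ketene acetal of 17 (chain at C5 cis to the alkenyl group; acetal geometry undefined) | C[Si](C)(C)C#CCC[C@H]1C(=C(O[Si](C)(C)C)OCC[Si](C)(C)C)CC[C@@]1(O[Si](C)(C)C(C)(C)C)/C(C)=C/CC/C(C)=C/CO[Si](c1ccccc1)(c1ccccc1)C(C)(C)C | intermediate (not isolated)
17 | 2-(trimethylsilyl)ethyl (2S,3S)-3-[(tert-butyldimethylsilyl)oxy]-3-{(2E,6E)-8-[(tert-butyldiphenylsilyl)oxy]-6-methylocta-2,6-dien-2-yl}-2-[4-(trimethylsilyl)but-3-yn-1-yl]cyclopentane-1-carboxylate (chain cis to alkenyl, trans to silyloxy; C4 epimers) | C[Si](C)(C)C#CCC[C@H]1C(C(=O)OCC[Si](C)(C)C)CC[C@@]1(O[Si](C)(C)C(C)(C)C)/C(C)=C/CC/C(C)=C/CO[Si](c1ccccc1)(c1ccccc1)C(C)(C)C | intermediate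
18 | lithium ester enolate of 17 | C[Si](C)(C)C#CCC[C@H]1C(=C(O[Li])OCC[Si](C)(C)C)CC[C@@]1(O[Si](C)(C)C(C)(C)C)/C(C)=C/CC/C(C)=C/CO[Si](c1ccccc1)(c1ccccc1)C(C)(C)C | intermediate (not isolated)
19 | 2-(trimethylsilyl)ethyl (1S,2S,3S)-3-[(tert-butyldimethylsilyl)oxy]-3-{(2E,6E)-8-[(tert-butyldiphenylsilyl)oxy]-6-methylocta-2,6-dien-2-yl}-1-methyl-2-[4-(trimethylsilyl)but-3-yn-1-yl]cyclopentane-1-carboxylate | C[Si](C)(C)C#CCC[C@H]1[C@@](C)(C(=O)OCC[Si](C)(C)C)CC[C@@]1(O[Si](C)(C)C(C)(C)C)/C(C)=C/CC/C(C)=C/CO[Si](c1ccccc1)(c1ccccc1)C(C)(C)C | intermediate (not isolated)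
20 | 2-(trimethylsilyl)ethyl (1S,2S,3S)-2-(but-3-yn-1-yl)-3-[(tert-butyldimethylsilyl)oxy]-3-{(2E,6E)-8-[(tert-butyldiphenylsilyl)oxy]-6-methylocta-2,6-dien-2-yl}-1-methylcyclopentane-1-carboxylate (ester, butynyl and alkenyl groups all cis) | C#CCC[C@H]1[C@@](C)(C(=O)OCC[Si](C)(C)C)CC[C@@]1(O[Si](C)(C)C(C)(C)C)/C(C)=C/CC/C(C)=C/CO[Si](c1ccccc1)(c1ccccc1)C(C)(C)C | intermediate
21 | 2-(trimethylsilyl)ethyl 15-[(tert-butyldiphenylsilyl)oxy]-1-oxolabda-8(17),13E-dien-19-oate (5α-H, 9α-H, 10β-methyl, 4β-ester) | C=C1CC[C@@H]2[C@](C)(C(=O)CC[C@]2(C)C(=O)OCC[Si](C)(C)C)[C@H]1CC/C(C)=C/CO[Si](c1ccccc1)(c1ccccc1)C(C)(C)C | intermediate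
22 | 2-(trimethylsilyl)ethyl 15-[(tert-butyldiphenylsilyl)oxy]-1-hydroxylabda-8(17),13E-dien-19-oate (C1 epimers) | C=C1CC[C@@H]2[C@](C)(C(O)CC[C@]2(C)C(=O)OCC[Si](C)(C)C)[C@H]1CC/C(C)=C/CO[Si](c1ccccc1)(c1ccccc1)C(C)(C)C | intermediate
23 | 2-(trimethylsilyl)ethyl 15-[(tert-butyldiphenylsilyl)oxy]-1-[(imidazol-1-ylcarbonothioyl)oxy]labda-8(17),13E-dien-19-oate (C1 epimers) | C=C1CC[C@@H]2[C@](C)(C(OC(=S)n3ccnc3)CC[C@]2(C)C(=O)OCC[Si](C)(C)C)[C@H]1CC/C(C)=C/CO[Si](c1ccccc1)(c1ccccc1)C(C)(C)C | intermediate
24 | 2-(trimethylsilyl)ethyl 15-[(tert-butyldiphenylsilyl)oxy]labda-8(17),13E-dien-19-oate | C=C1CC[C@@H]2[C@](C)(CCC[C@]2(C)C(=O)OCC[Si](C)(C)C)[C@H]1CC/C(C)=C/CO[Si](c1ccccc1)(c1ccccc1)C(C)(C)C | intermediate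
25 | isocupressic acid, 15-hydroxylabda-8(17),13E-dien-19-oic acid | C=C1CC[C@@H]2[C@](C)(CCC[C@]2(C)C(=O)O)[C@H]1CC/C(C)=C/CO | intermediate
26 | oleoyl chloride, (9Z)-octadec-9-enoyl chloride | CCCCCCCC/C=C\CCCCCCCC(=O)Cl | starting material
27 | 15-[(9Z)-octadec-9-enoyloxy]labda-8(17),13E-dien-19-oic acid (4S,5R,9S,10R) | C=C1CC[C@@H]2[C@](C)(CCC[C@]2(C)C(=O)O)[C@H]1CC/C(C)=C/COC(=O)CCCCCCC/C=C\CCCCCCCC | target

**Step count and risks**

Total: 15 steps. Longest linear sequence: 14 steps (steps 1–4, then 6–15; step 5 is a one-step branch).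

Steps most likely to fail, with fallbacks:

(a) Key step 10 (proposed new method). Closure through the seven-membered array may be slow, so that attack of the silyl ether oxygen on the activated alkyne, reaction through the other rotamer about C1–C10 (cis-fused decalone) or migration of the new exocyclic alkene could compete. The fallback uses known reactions, sets out from 20 and comes back at 21. A bromonium-induced semipinacol rearrangement (N-bromosuccinimide, propylene oxide, CH2Cl2, −78 °C), a known ring expansion of 1-alkenylcycloalkanols and their silyl ethers, should move C5 from C1 to C10 anti to the bromonium ion and give the ring A bromo ketone F1. The bromonium ion of the remote C13=C14 alkene has no internal nucleophile and should revert. Bu3SnH/AIBN (slow addition, benzene, 80 °C) should then close ring B by 6-exo-dig cyclisation of the C9 radical onto the terminal alkyne, with the side chain equatorial in a chair transition state, and reduce the vinyl radical to the C8=C17 methylene of 21.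

(b) Step 8. Facial selectivity may be poor, because the branched alkenyl group competes with the silyloxy group in shielding C5, and addition at the neopentyl-like β-carbon may be sluggish. The fallback makes the carbon substituent on C1 slim during the addition and builds the alkene afterwards; it sets out from 5 (with 9 and 14) and comes back at 20. Treatment of 5 with n-BuLi and then water should give the terminal enyne F2. Enantioselective addition of its zinc alkynylide to 9 (Me2Zn, chiral salen ligand, toluene) should give the (S)-alkynyl carbinol F3, and Me3SiCl/imidazole its trimethylsilyl ether F4. The same CuBr·SMe2/Me3SiCl-mediated addition of 15 should now enter anti to the silyloxy group without competition and give the conjugate adduct F5. LiN(i-Pr)2/MeI followed by K2CO3/MeOH, which cleaves both the O–Si and the C–Si bond, should give the methylated diynol F6. The known hydroxyl-directed anti-carbomagnesiation of propargylic alcohols (MeMgBr, CuI cat., THF, reflux, then water) should deliver methyl to C10 and hydrogen to C9 and give the E-alkenyl carbinol F7. TBSOTf/2,6-lutidine returns to 20.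

(c) Step 6. Enantioselectivity may be insufficient, hydrozirconation may give some of the regioisomeric alkenyl metal, and methyl transfer from zinc may compete. The fallback gives up catalyst control for a stoichiometric addition followed by resolution; it sets out from 7 (with 9) and comes back at 12. Cp2Zr(H)Cl followed by I2 should give the E-alkenyl iodide F8, which can be purified from its regioisomer. Iodine–lithium exchange (t-BuLi, Et2O, −78 °C), transmetalation with CeCl3 and addition to 9 should give the racemic carbinol F9. Separation of the enantiomers by preparative chromatography on a chiral stationary phase gives 12.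

**Further compounds**

F1 | step 10 | 2-(trimethylsilyl)ethyl 9-bromo-15-[(tert-butyldiphenylsilyl)oxy]-1-oxo-8,9-secolabd-13E-en-8(17)-yn-19-oate (C9 epimers) | C#CCC[C@H]1[C@@](C)(C(=O)OCC[Si](C)(C)C)CCC(=O)[C@]1(C)C(Br)CC/C(C)=C/CO[Si](c1ccccc1)(c1ccccc1)C(C)(C)C
F2 | step 8 | tert-butyl{[(2E)-3-methylhept-2-en-6-yn-1-yl]oxy}diphenylsilane | C#CCC/C(C)=C/CO[Si](c1ccccc1)(c1ccccc1)C(C)(C)C
F3 | step 8 | 2-(trimethylsilyl)ethyl (3S)-3-{(5E)-7-[(tert-butyldiphenylsilyl)oxy]-5-methylhept-5-en-1-yn-1-yl}-3-hydroxycyclopent-1-ene-1-carboxylate | C[Si](C)(C)CCOC(=O)C1=C[C@](O)(C#CCC/C(C)=C/CO[Si](c2ccccc2)(c2ccccc2)C(C)(C)C)CC1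
F4 | step 8 | trimethylsilyl ether of F3 | C[Si](C)(C)CCOC(=O)C1=C[C@](O[Si](C)(C)C)(C#CCC/C(C)=C/CO[Si](c2ccccc2)(c2ccccc2)C(C)(C)C)CC1
F5 | step 8 | 2-(trimethylsilyl)ethyl (2S,3S)-3-{(5E)-7-[(tert-butyldiphenylsilyl)oxy]-5-methylhept-5-en-1-yn-1-yl}-3-[(trimethylsilyl)oxy]-2-[4-(trimethylsilyl)but-3-yn-1-yl]cyclopentane-1-carboxylate (C4 epimers) | C[Si](C)(C)C#CCC[C@H]1C(C(=O)OCC[Si](C)(C)C)CC[C@@]1(O[Si](C)(C)C)C#CCC/C(C)=C/CO[Si](c1ccccc1)(c1ccccc1)C(C)(C)C
F6 | step 8 | 2-(trimethylsilyl)ethyl (1S,2S,3S)-2-(but-3-yn-1-yl)-3-{(5E)-7-[(tert-butyldiphenylsilyl)oxy]-5-methylhept-5-en-1-yn-1-yl}-3-hydroxy-1-methylcyclopentane-1-carboxylate | C#CCC[C@H]1[C@@](C)(C(=O)OCC[Si](C)(C)C)CC[C@@]1(O)C#CCC/C(C)=C/CO[Si](c1ccccc1)(c1ccccc1)C(C)(C)C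
F7 | step 8 | 2-(trimethylsilyl)ethyl (1S,2S,3S)-2-(but-3-yn-1-yl)-3-{(2E,6E)-8-[(tert-butyldiphenylsilyl)oxy]-6-methylocta-2,6-dien-2-yl}-3-hydroxy-1-methylcyclopentane-1-carboxylate | C#CCC[C@H]1[C@@](C)(C(=O)OCC[Si](C)(C)C)CC[C@@]1(O)/C(C)=C/CC/C(C)=C/CO[Si](c1ccccc1)(c1ccccc1)C(C)(C)C
F8 | step 6 | tert-butyl{[(2E,6E)-7-iodo-3-methylocta-2,6-dien-1-yl]oxy}diphenylsilane | C/C(I)=C\CC/C(C)=C/CO[Si](c1ccccc1)(c1ccccc1)C(C)(C)C
F9 | step 6 | racemic 2-(trimethylsilyl)ethyl 3-{(2E,6E)-8-[(tert-butyldiphenylsilyl)oxy]-6-methylocta-2,6-dien-2-yl}-3-hydroxycyclopent-1-ene-1-carboxylate | C[Si](C)(C)CCOC(=O)C1=CC(O)(/C(C)=C/CC/C(C)=C/CO[Si](c2ccccc2)(c2ccccc2)C(C)(C)C)CC1
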